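Ring A is cut at C5–C4 and C1=C6, which traces it back to ethyl vinyl ketone and a racemic 2-naphthylpropanal whose formyl carbon is C6. The route exploits the fact that the only stereocentre, the benzylic quaternary carbon C5, sits next to C6: as an aldehyde alpha-carbon it racemises, so one amine-catalysed Michael–aldol step converts both enantiomers into a single (R)-4-aryl-2,4-dimethylcyclohexenone, building ring A, two C–C bonds and C5. The precursor is a 5,8-dimethoxynaphthalene carrying the propanal side chain next to a tert-butyl ester, the latent lactone carbonyl. A later 1,3-transposition from the C2 oxygen delivers C7 to C6; enol lactonisation, quinone unmasking and hypotaurine annulation finish.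

Key step: step 6

Atom labels: ring A is C1 (methyl-bearing alkene carbon), C2, C3, C4, C5 (quaternary carbon) and C6; C7 is the enol-ester CH.

Assumption: the fluoride-labile silylaryl triflate 1 is taken as a catalogue aryne precursor, because an amide base strong enough to dehydrohalogenate a bromoarene would also destroy the electrophilic pyrone 2.

Step 1
Reactants: 1 3,6-dimethoxy-2-(trimethylsilyl)phenyl trifluoromethanesulfonate; 2 methyl coumalate
Product: 5 methyl 5,8-dimethoxy-2-naphthoate, via 3,6-dimethoxybenzyne 3 (not isolated), via bridged lactone cycloadduct 4 (not isolated)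
Conditions: CsF, MeCN, 25→60 °C
Reagents that add atoms: none
Why: Fluoride-induced 1,2-elimination releases the symmetrical aryne, which undergoes Diels–Alder cycloaddition across C3 and C6 of the pyrone and then retro-Diels–Alder loss of CO2 to aromatise, so the ester can only end up at a beta-position of the new naphthalene ring.

Step 2
Reactants: 5 methyl 5,8-dimethoxy-2-naphthoate
Product: 6 tert-butyl 5,8-dimethoxy-2-naphthoate
Conditions: KOtBu, THF, 0→25 °C
Reagents that add atoms: potassium tert-butoxide, CC(C)(C)[O-].[K+]
Why: Transesterification by alkoxide exchange on a non-enolisable aryl ester, driven by the poorly soluble potassium methoxide, installs the bulky ester that later directs metalation and resists acyl transfer.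

Step 3
Reactants: 6 tert-butyl 5,8-dimethoxy-2-naphthoate; 7 2-bromopropene
Product: 10 tert-butyl 5,8-dimethoxy-3-(prop-1-en-2-yl)-2-naphthoate, via arylmagnesium amide 8 (not isolated), via arylzinc chloride 9 (not isolated)
Conditions: TMP2Mg·2LiCl, THF, 0→25 °C; ZnCl2; then 7, Pd(PPh3)4 (cat.), 25→50 °C
Reagents that add atoms: none
Why: Ester-directed ortho-magnesiation by the hindered amide base should occur at C3 because C1 is shielded by the peri methoxy group, and transmetalation to zinc followed by Negishi cross-coupling with the alkenyl bromide forms the aryl–isopropenyl bond without touching the tert-butyl ester.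

Step 4
Reactants: 10 tert-butyl 5,8-dimethoxy-3-(prop-1-en-2-yl)-2-naphthoate
Product: 12 tert-butyl 3-(1-hydroxypropan-2-yl)-5,8-dimethoxy-2-naphthoate (racemic), via B-alkyl-9-BBN adduct 11 (not isolated)
Conditions: 9-BBN, THF, 0→50 °C; then 30% H2O2, aq. NaOH, 0 °C
Reagents that add atoms: hydrogen peroxide, OO
Why: Anti-Markovnikov hydroboration–oxidation places the oxygen on the terminal carbon without ever generating a benzylic cation next to the ester (which an epoxide-rearrangement route would risk trapping as a phthalide), and the new stereocentre is racemic by design.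

Step 5
Reactants: 12 tert-butyl 3-(1-hydroxypropan-2-yl)-5,8-dimethoxy-2-naphthoate (racemic)
Product: 13 tert-butyl 5,8-dimethoxy-3-(1-oxopropan-2-yl)-2-naphthoate (racemic)
Conditions: Dess–Martin periodinane, NaHCO3, CH2Cl2, 0→25 °C
Reagents that add atoms: none
Why: Dess–Martin oxidation under buffered anhydrous conditions stops at the aldehyde, whose alpha-aryl stereocentre is left racemic and labile as the key step requires.

Step 6
Reactants: 13 tert-butyl 5,8-dimethoxy-3-(1-oxopropan-2-yl)-2-naphthoate (racemic); 14 ethyl vinyl ketone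
Product: 16 tert-butyl 3-[(1R)-1,3-dimethyl-4-oxocyclohex-2-en-1-yl]-5,8-dimethoxy-2-naphthoate, via keto aldehyde 15 (not isolated)
Conditions: 14 (2 equiv), 9-amino-9-deoxy-epi-quinine or its quinidine-derived pseudo-enantiomer (20 mol %, whichever gives the R product), 2-FC6H4CO2H (40 mol %), toluene, 40 °C; then pyrrolidine, AcOH (30 mol % each), 50 °C
Reagents that add atoms: none
Why: The primary amine condenses with either enantiomer of 13 to the same trisubstituted enamine, whose nucleophilic carbon C5 adds to the terminal carbon C4 of 14 activated by hydrogen bonding to the protonated quinuclidine, and hydrolysis releases keto aldehyde 15, in which the ketone enol or enamine attacks the non-enolisable neopentyl aldehyde through C1 and dehydrates to enone 16. The closest known reaction type is the primary-amine-catalysed Michael addition of alpha-branched aldehydes to vinyl ketones followed by aldol condensation, an organocatalytic Robinson annulation. Ring A closes by a 6-(enolendo)-exo-trig aldol addition and loss of water. The C5 stereocentre is set under catalyst control: the cinchona scaffold shields one face of the enamine and delivers the enone to the other, so the racemising aldehyde is funnelled dynamically into one enantiomer. The step needs enantiofacial selectivity, mono-addition and a single aldol regiochemistry; these are secured by the one enamine geometry favoured by allylic strain around the ortho-substituted naphthyl group, by the quaternary adduct having no alpha-hydrogen left, and by the fact that only attack through C1 gives a six-membered ring, while the tert-butyl ester resists acyl transfer to the catalyst nitrogen or the enol oxygen.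

Step 7
Reactants: 16 tert-butyl 3-[(1R)-1,3-dimethyl-4-oxocyclohex-2-en-1-yl]-5,8-dimethoxy-2-naphthoate
Product: 17 tert-butyl 3-[(1R)-4-hydroxy-1,3-dimethylcyclohex-2-en-1-yl]-5,8-dimethoxy-2-naphthoate (both carbinol epimers)
Conditions: NaBH4, CeCl3·7H2O, MeOH, −40→0 °C
Reagents that add atoms: none
Why: Luche reduction delivers hydride 1,2 to the enone carbonyl only, and the configuration of the new carbinol carbon C2 is left uncontrolled because this centre is destroyed again in step 9.

Step 8
Reactants: 17 tert-butyl 3-[(1R)-4-hydroxy-1,3-dimethylcyclohex-2-en-1-yl]-5,8-dimethoxy-2-naphthoate (both carbinol epimers); 18 tributyl(iodomethyl)stannane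
Product: 19 tert-butyl 3-[(1R)-1,3-dimethyl-4-[(tributylstannyl)methoxy]cyclohex-2-en-1-yl]-5,8-dimethoxy-2-naphthoate (both ether epimers)
Conditions: KH, THF, 0 °C; then 18, 18-crown-6 (cat.), 25 °C
Reagents that add atoms: none
Why: Williamson etherification of the potassium alkoxide by the iodomethylstannane gives the stannylmethyl ether needed for the Wittig–Still rearrangement, the remote hindered ester being inert to the alkoxide.

Step 9
Reactants: 19 tert-butyl 3-[(1R)-1,3-dimethyl-4-[(tributylstannyl)methoxy]cyclohex-2-en-1-yl]-5,8-dimethoxy-2-naphthoate (both ether epimers)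
Product: 21 tert-butyl 3-[(1R)-2-(hydroxymethyl)-1,3-dimethylcyclohex-3-en-1-yl]-5,8-dimethoxy-2-naphthoate (both C6 epimers), via lithiomethyl ether 20 (not isolated)
Conditions: n-BuLi, THF, −78 °C; then H2O
Reagents that add atoms: none
Why: Tin–lithium exchange outpaces addition to the hindered tert-butyl ester at −78 °C, and the resulting alkoxymethyllithium undergoes the Wittig–Still [2,3]-sigmatropic rearrangement, bonding C7 to C6 on the face from which the C2 oxygen departs while the alkene moves to C1=C2, so each carbinol epimer gives one C6 epimer and both are erased in step 12.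

Step 10
Reactants: 21 tert-butyl 3-[(1R)-2-(hydroxymethyl)-1,3-dimethylcyclohex-3-en-1-yl]-5,8-dimethoxy-2-naphthoate (both C6 epimers)
Product: 22 tert-butyl 3-[(1R)-2-formyl-1,3-dimethylcyclohex-3-en-1-yl]-5,8-dimethoxy-2-naphthoate (both C6 epimers)
Conditions: Dess–Martin periodinane, NaHCO3, CH2Cl2, 0 °C
Reagents that add atoms: none
Why: Buffered Dess–Martin oxidation converts the primary alcohol into the beta,gamma-unsaturated aldehyde without base or acid that could move the C1=C2 alkene into conjugation.

Step 11
Reactants: 22 tert-butyl 3-[(1R)-2-formyl-1,3-dimethylcyclohex-3-en-1-yl]-5,8-dimethoxy-2-naphthoate (both C6 epimers)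
Product: 23 3-[(1R)-2-formyl-1,3-dimethylcyclohex-3-en-1-yl]-5,8-dimethoxy-2-naphthoic acid (both C6 epimers)
Conditions: CF3CO2H/CH2Cl2 (1:4), 1,3-dimethoxybenzene, 0 °C
Reagents that add atoms: none
Why: Acidolysis of the tert-butyl ester proceeds by E1 loss of isobutene irrespective of the steric shielding of the acyl carbon, the arene scavenger protecting the dimethoxynaphthalene from tert-butylation and the low temperature limiting enolisation of the aldehyde.

Step 12
Reactants: 23 3-[(1R)-2-formyl-1,3-dimethylcyclohex-3-en-1-yl]-5,8-dimethoxy-2-naphthoic acid (both C6 epimers)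
Product: 25 (S)-dimethoxy dienol lactone (seven-membered enol lactone O–C(=O)–aryl–aryl–C5–C6=C7 fused to the 2,3-bond of 5,8-dimethoxynaphthalene and through C5–C6 to ring A with C1=C2), via acid chloride 24 (not isolated)
Conditions: Me2C=C(Cl)NMe2, CH2Cl2, 0 °C; then Et3N, DMAP (cat.), high dilution, 0→25 °C
Reagents that add atoms: none
Why: Enol lactonisation, in which the neutral chloroenamine converts the acid into the aroyl chloride and amine base then drains the reversibly formed dienol of the aldehyde (oxygen syn to C5) by O-acylation in a 7-(enolendo)-exo-trig closure, C-acylation at C6 being disfavoured because it would join two quaternary carbons; C5 is untouched and becomes S only through the change in CIP priorities.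

Step 13
Reactants: 25 (S)-dimethoxy dienol lactone
Product: 26 (S)-naphthoquinone dienol lactone (5,8-dione of 25)
Conditions: (NH4)2Ce(NO3)6, MeCN/H2O, 0 °C
Reagents that add atoms: water, O
Why: Oxidative demethylation of the para-dimethoxyarene by (NH4)2Ce(NO3)6 proceeds through the arene radical cation, which is far easier to form than any oxidation of the acyloxydiene, and gives the naphthoquinone.

Step 14
Reactants: 26 (S)-naphthoquinone dienol lactone; 27 hypotaurine
Product: 30 CNP0348176.1 (target, S at C5), via sulfonyl hydroquinone 28 (not isolated), via sulfonyl quinone 29 (not isolated)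
Conditions: MeCN/EtOH/H2O, air, 25 °C
Reagents that add atoms: none
Why: Hypotaurine annulation, in which the sulfinate should add in a conjugate sense to the quinone carbon beta to the more electron-poor carbonyl (the one whose ring carbon is para to the ring carbon bearing the lactone carbonyl), air reoxidises the hydroquinone, the tethered amine closes the six-membered ring at the neighbouring carbon and a second aerial oxidation should give the aminoquinone, the regioisomer from attack at the other carbon being the expected minor product to be removed by chromatography.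

Compound list

1 | 3,6-dimethoxy-2-(trimethylsilyl)phenyl trifluoromethanesulfonate | COc1ccc(OC)c(OS(=O)(=O)C(F)(F)F)c1[Si](C)(C)C | starting material
2 | methyl coumalate (methyl 2-oxo-2H-pyran-5-carboxylate) | COC(=O)C1=COC(=O)C=C1 | starting material
3 | 3,6-dimethoxybenzyne | COC1=CC=C(OC)C#C1 | intermediate
4 | methyl 5,8-dimethoxy-10-oxo-1,4-dihydro-1,4-(epoxymethano)naphthalene-2-carboxylate (racemic bridged lactone cycloadduct) | COC(=O)C1=CC2C(=O)OC1c1c(OC)ccc(OC)c12 | intermediate
5 | methyl 5,8-dimethoxy-2-naphthoate | COC(=O)c1ccc2c(OC)ccc(OC)c2c1 | intermediate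
6 | tert-butyl 5,8-dimethoxy-2-naphthoate | CC(C)(C)OC(=O)c1ccc2c(OC)ccc(OC)c2c1 | intermediate
7 | 2-bromopropene | CC(Br)=C | starting material
8 | [3-(tert-butoxycarbonyl)-5,8-dimethoxynaphthalen-2-yl](2,2,6,6-tetramethylpiperidin-1-yl)magnesium (LiCl complex) | CC1(C)CCCC(C)(C)N1[Mg]c1cc2c(OC)ccc(OC)c2cc1C(=O)OC(C)(C)C | intermediate
9 | [3-(tert-butoxycarbonyl)-5,8-dimethoxynaphthalen-2-yl]zinc chloride | Cl[Zn]c1cc2c(OC)ccc(OC)c2cc1C(=O)OC(C)(C)C | intermediate
10 | tert-butyl 5,8-dimethoxy-3-(prop-1-en-2-yl)-2-naphthoate | CC(=C)c1cc2c(OC)ccc(OC)c2cc1C(=O)OC(C)(C)C | intermediate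
11 | tert-butyl 3-[1-(9-borabicyclo[3.3.1]nonan-9-yl)propan-2-yl]-5,8-dimethoxy-2-naphthoate (racemic) | CC(CB1C2CCCC1CCC2)c1cc2c(OC)ccc(OC)c2cc1C(=O)OC(C)(C)C | intermediate
12 | tert-butyl 3-(1-hydroxypropan-2-yl)-5,8-dimethoxy-2-naphthoate (racemic) | CC(CO)c1cc2c(OC)ccc(OC)c2cc1C(=O)OC(C)(C)C | intermediate
13 | tert-butyl 5,8-dimethoxy-3-(1-oxopropan-2-yl)-2-naphthoate (racemic, configurationally labile) | CC(C=O)c1cc2c(OC)ccc(OC)c2cc1C(=O)OC(C)(C)C | intermediate
14 | ethyl vinyl ketone (pent-1-en-3-one) | CCC(=O)C=C | starting material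
15 | tert-butyl 5,8-dimethoxy-3-[(2S)-2-methyl-1,5-dioxoheptan-2-yl]-2-naphthoate | CCC(=O)CC[C@](C)(C=O)c1cc2c(OC)ccc(OC)c2cc1C(=O)OC(C)(C)C | intermediate
16 | tert-butyl 3-[(1R)-1,3-dimethyl-4-oxocyclohex-2-en-1-yl]-5,8-dimethoxy-2-naphthoate | CC1=C[C@](C)(c2cc3c(OC)ccc(OC)c3cc2C(=O)OC(C)(C)C)CCC1=O | intermediate
17 | tert-butyl 3-[(1R)-4-hydroxy-1,3-dimethylcyclohex-2-en-1-yl]-5,8-dimethoxy-2-naphthoate (both carbinol epimers) | CC1=C[C@](C)(c2cc3c(OC)ccc(OC)c3cc2C(=O)OC(C)(C)C)CCC1O | intermediate
18 | tributyl(iodomethyl)stannane | CCCC[Sn](CCCC)(CCCC)CI | starting material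
19 | tert-butyl 3-[(1R)-1,3-dimethyl-4-[(tributylstannyl)methoxy]cyclohex-2-en-1-yl]-5,8-dimethoxy-2-naphthoate (both ether epimers) | CC1=C[C@](C)(c2cc3c(OC)ccc(OC)c3cc2C(=O)OC(C)(C)C)CCC1OC[Sn](CCCC)(CCCC)CCCC | intermediate
20 | tert-butyl 3-[(1R)-4-(lithiomethoxy)-1,3-dimethylcyclohex-2-en-1-yl]-5,8-dimethoxy-2-naphthoate | CC1=C[C@](C)(c2cc3c(OC)ccc(OC)c3cc2C(=O)OC(C)(C)C)CCC1OC[Li] | intermediate
21 | tert-butyl 3-[(1R)-2-(hydroxymethyl)-1,3-dimethylcyclohex-3-en-1-yl]-5,8-dimethoxy-2-naphthoate (both C6 epimers) | CC1=CCC[C@@](C)(c2cc3c(OC)ccc(OC)c3cc2C(=O)OC(C)(C)C)C1CO | intermediate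
22 | tert-butyl 3-[(1R)-2-formyl-1,3-dimethylcyclohex-3-en-1-yl]-5,8-dimethoxy-2-naphthoate (both C6 epimers) | CC1=CCC[C@@](C)(c2cc3c(OC)ccc(OC)c3cc2C(=O)OC(C)(C)C)C1C=O | intermediate
23 | 3-[(1R)-2-formyl-1,3-dimethylcyclohex-3-en-1-yl]-5,8-dimethoxy-2-naphthoic acid (both C6 epimers) | CC1=CCC[C@@](C)(c2cc3c(OC)ccc(OC)c3cc2C(=O)O)C1C=O | intermediate
24 | 3-[(1R)-2-formyl-1,3-dimethylcyclohex-3-en-1-yl]-5,8-dimethoxy-2-naphthoyl chloride | CC1=CCC[C@@](C)(c2cc3c(OC)ccc(OC)c3cc2C(Cl)=O)C1C=O | intermediate
25 | (S)-dimethoxy dienol lactone: seven-membered enol lactone O–C(=O)–aryl–aryl–C5–C6=C7 fused to the 2,3-bond of 5,8-dimethoxynaphthalene; C5 (S, methyl) and C6 shared with ring A, which carries the C1 methyl and the C1=C2 alkene | CC1=CCC[C@]2(C)C1=COC(=O)c1cc3c(OC)ccc(OC)c3cc12 | intermediate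
26 | (S)-naphthoquinone dienol lactone: 25 with the dimethoxy ring as the 5,8-quinone | CC1=CCC[C@]2(C)C1=COC(=O)c1cc3c(cc12)C(=O)C=CC3=O | intermediate
27 | hypotaurine (2-aminoethanesulfinic acid) | NCCS(=O)O | starting material
28 | hydroquinone form of 26 carrying a 2-aminoethylsulfonyl group on the carbon that is sulfur-bound in 30 | CC1=CCC[C@]2(C)C1=COC(=O)c1cc3c(O)c(S(=O)(=O)CCN)cc(O)c3cc12 | intermediate
29 | quinone 26 carrying the 2-aminoethylsulfonyl group on the same carbon | CC1=CCC[C@]2(C)C1=COC(=O)c1cc3c(cc12)C(=O)C=C(C3=O)S(=O)(=O)CCN | intermediate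
30 | CNP0348176.1: quinone 26 fused at its two quinone CH carbons to a 1,1-dioxo-1,4-thiazinane ring (S and NH on the quinone alkene), C5 S | CC1=CCC[C@]2(C)C1=COC(=O)c1cc3c(cc12)C(=O)C1=C(C3=O)S(=O)(=O)CCN1 | target

Total step count: 14. Longest linear sequence: 14 steps (from 1 and 2 to 30).

Steps most likely to fail

Step 6. Enamine formation from the ortho-substituted, alpha-branched aldehyde may be slow, and the facial bias of the catalyst may be eroded by a mixture of enamine geometries or by retro-Michael equilibration before the aldol closure. The fallback moves the chirality source from a catalyst to a stoichiometric auxiliary. Racemic 13 is condensed with (S)-1-phenylethylamine (or its mirror image, chosen by the sense of induction required) in toluene over molecular sieves to give chiral imine F1. Its secondary enamine tautomer adds to 14 in a chiral-imine Michael addition (aza-ene-like, internal proton transfer) to give adduct imine F2. Aqueous acetic acid releases keto aldehyde 15, and pyrrolidinium acetate or KOH in MeOH closes ring A, rejoining the route at 16.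

Step 14. The sulfinate may add to both quinone carbons with little bias, and the free amine may open the enol lactone by acyl transfer before the thiazine ring has closed. The fallback builds the thiazine before the lactone exists. Homoallylic alcohol 21 is oxidised with (NH4)2Ce(NO3)6 to quinone alcohol F3, and hypotaurine in aqueous MeCN/EtOH under air gives thiazinoquinone alcohol F4, at which stage the regioisomers can be separated without a labile lactone present. Dess–Martin oxidation gives aldehyde F5 and CF3CO2H acidolysis gives acid F6. The chloroenamine/Et3N enol lactonisation of step 12, through acid chloride F7, then arrives directly at 30.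

Step 9. Butyllithium may add to the ester, or the alkoxymethyllithium may undergo a [1,2]-shift or simple protonation instead of the [2,3]-shift onto the neopentyl alkene carbon. The fallback places C7 on C6 by conjugate addition. Enone 16 is treated with (isopropoxydimethylsilyl)methylmagnesium chloride and catalytic CuBr·SMe2, and the regiodefined magnesium enolate is trapped with PhNTf2 as enol triflate F8. Formate reduction catalysed by Pd(OAc)2/PPh3 (HCO2H, Bu3N, DMF) removes the triflate and leaves the C1=C2 alkene in silane F9. Tamao–Fleming oxidation (H2O2, KF, KHCO3, THF/MeOH) then returns homoallylic alcohol 21.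

Further compounds

F1 | step 6 | tert-butyl 5,8-dimethoxy-3-[1-{[(1S)-1-phenylethyl]imino}propan-2-yl]-2-naphthoate (labile at the alpha-carbon) | C[C@H](N=CC(C)c1cc2c(OC)ccc(OC)c2cc1C(=O)OC(C)(C)C)c1ccccc1
F2 | step 6 | tert-butyl 5,8-dimethoxy-3-[(2S)-2-methyl-5-oxo-1-{[(1S)-1-phenylethyl]imino}heptan-2-yl]-2-naphthoate | CCC(=O)CC[C@](C)(C=N[C@@H](C)c1ccccc1)c1cc2c(OC)ccc(OC)c2cc1C(=O)OC(C)(C)C
F3 | step 14 | tert-butyl 3-[(1R)-2-(hydroxymethyl)-1,3-dimethylcyclohex-3-en-1-yl]-5,8-dioxo-5,8-dihydronaphthalene-2-carboxylate (both C6 epimers) | CC1=CCC[C@@](C)(c2cc3c(cc2C(=O)OC(C)(C)C)C(=O)C=CC3=O)C1CO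
F4 | step 14 | thiazinoquinone alcohol: F3 fused at the quinone CH carbons to the 1,1-dioxo-1,4-thiazinane ring in the orientation of 30 | CC1=CCC[C@@](C)(c2cc3c(cc2C(=O)OC(C)(C)C)C(=O)C2=C(NCCS2(=O)=O)C3=O)C1CO
F5 | step 14 | thiazinoquinone aldehyde: F4 with the hydroxymethyl group oxidised to formyl | CC1=CCC[C@@](C)(c2cc3c(cc2C(=O)OC(C)(C)C)C(=O)C2=C(NCCS2(=O)=O)C3=O)C1C=O
F6 | step 14 | thiazinoquinone aldehyde acid: F5 with the free carboxylic acid | CC1=CCC[C@@](C)(c2cc3c(cc2C(=O)O)C(=O)C2=C(NCCS2(=O)=O)C3=O)C1C=O
F7 | step 14 | thiazinoquinone aldehyde acid chloride (formed in the flask) | CC1=CCC[C@@](C)(c2cc3c(cc2C(Cl)=O)C(=O)C2=C(NCCS2(=O)=O)C3=O)C1C=O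
F8 | step 9 | tert-butyl 3-[(1R)-2-{[dimethyl(propan-2-yloxy)silyl]methyl}-1,3-dimethyl-4-(trifluoromethylsulfonyloxy)cyclohex-3-en-1-yl]-5,8-dimethoxy-2-naphthoate (both C6 epimers) | CC1=C(OS(=O)(=O)C(F)(F)F)CC[C@@](C)(c2cc3c(OC)ccc(OC)c3cc2C(=O)OC(C)(C)C)C1C[Si](C)(C)OC(C)C
F9 | step 9 | tert-butyl 3-[(1R)-2-{[dimethyl(propan-2-yloxy)silyl]methyl}-1,3-dimethylcyclohex-3-en-1-yl]-5,8-dimethoxy-2-naphthoate (both C6 epimers) | CC1=CCC[C@@](C)(c2cc3c(OC)ccc(OC)c3cc2C(=O)OC(C)(C)C)C1C[Si](C)(C)OC(C)C
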